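**Retrosynthetic overview**
- The (12Z,14E)-diene is made last, by Wittig reaction of a ring-bearing, non-stabilised ylide (ylide carbon = C12 of the side chain) with (E)-but-2-enal, which supplies the 14E alkene.
- The ring-to-side-chain bond (ring C2 to acyl C1) comes from a photochemical 1,3-acyl shift (photo-Fries type) of the enol 12-bromododecanoates of (S)-4-hydroxycyclohexane-1,3-dione. The esters are made and irradiated in one operation, before the light-sensitive diene exists.
- The only ring, the cyclohexane-1,3-dione, is closed by a new lactone-opening Dieckmann cyclisation of (S)-5-acetyl-γ-butyrolactone, which also frees the ring hydroxyl without protecting groups.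
- The single stereocentre is bought in (S)-5-oxotetrahydrofuran-2-carboxylic acid (L-glutamic acid pool), and no bond to it is made or broken.

Assumption: the β-triketone and the 1,3-dione are each drawn as one tautomer of a fast equilibrium, and 1, 7 and 13 (at least 99 % E) are taken as catalogue compounds.

**Step 1**
Reactants: 1 (S)-5-oxotetrahydrofuran-2-carboxylic acid
Product: 3 (S)-5-acetyldihydrofuran-2(3H)-one, via acid chloride 2 (not isolated)
Conditions: (COCl)2 (1.2 equiv), DMF (cat.), CH2Cl2, 0 °C to rt, evaporate; then MeMgBr (1.05 equiv), Fe(acac)3 (3 mol %), THF, −78 °C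
Reagents that add atoms: oxalyl chloride ClC(=O)C(=O)Cl (chlorine of 2 only); methylmagnesium bromide C[Mg]Br
Why: Neutral acid chloride formation and iron-catalysed acyl chloride–Grignard cross-coupling (ketone synthesis) are both faster than attack on the lactone or on the product ketone at −78 °C, and no base is present to enolise the α-carbon, so the stereocentre bought in 1 is carried through unchanged.

**Step 2**
Reactants: 3 (S)-5-acetyldihydrofuran-2(3H)-one
Product: 6 (S)-4-hydroxycyclohexane-1,3-dione, via lithium enolate 4 (not isolated), via bridged hemiketal alkoxide 5 (not isolated)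
Conditions: LiN(SiMe3)2 (2.1 equiv), THF (0.02 M), −78 °C to −20 °C; then HCl (2 M in Et2O), −78 °C
Reagents that add atoms: none
Why: Proposed new method: a lactone-opening, Dieckmann-type (intramolecular Claisen) ring closure in which kinetic deprotonation of the methyl group (the hindered, acyloxy-bearing methine is left alone, so the stereocentre is kept) gives enolate 4, whose carbon adds 6-exo to the lactone carbonyl to give the 7-oxanorbornane hemiketal alkoxide 5, which collapses by breaking the ring C–O bond to release the C4 alkoxide, and deprotonation of the new, strongly acidic 1,3-dione makes the sequence irreversible; the closest known reaction types are the base-mediated cyclisation of 5-oxohexanoate esters to cyclohexane-1,3-diones and the intermolecular Claisen acylation of ketone enolates by γ-lactones, neither of which has been shown for a γ-acyl-γ-butyrolactone closing through a bridged intermediate.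

**Step 3**
Reactants: 6 (S)-4-hydroxycyclohexane-1,3-dione; 7 12-bromododecanoic acid
Product: 11 (S)-2-(12-bromododecanoyl)-3,6-dihydroxycyclohex-2-en-1-one, via 12-bromododecanoyl chloride 8 (not isolated), via 4-hydroxy enol ester 9 (not isolated), via 6-hydroxy enol ester 10 (not isolated)
Conditions: 7, (COCl)2 (1.2 equiv), DMF (cat.), CH2Cl2, rt, evaporate; then 6, Et3N (1.05 equiv), CH2Cl2, −40 °C to 0 °C; cold aq. NaH2PO4 wash, solvent switch to degassed MeCN (5 mM), no purification; then hν (254 nm, low-pressure Hg lamp, quartz flow coil), 20 °C, residence time set for full conversion of 9 and 10 (HPLC)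
Reagents that add atoms: oxalyl chloride ClC(=O)C(=O)Cl (chlorine of 8 only)
Why: Enol esterification of the 1,3-dione by the acid chloride (Et3N ionises the vinylogous acid, pKa about 5, and the enolate oxygens are acylated far faster than the neutral secondary alcohol, giving mainly 9 and some 10) is followed by a photo-Fries-type 1,3-acyl shift, in which the vinylogous-anhydride chromophore absorbs far more strongly at 254 nm than the C–Br bond, its excited state cleaves the O–acyl bond and the acyl group recombines at C2 inside the solvent cage, after which enolisation to the hydrogen-bonded triketone makes the shift irreversible; both enol esters converge on 11, so they need not be separated, this forms the ring–side-chain C–C bond, and no bond at the stereocentre is broken.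

**Step 4**
Reactants: 11 (S)-2-(12-bromododecanoyl)-3,6-dihydroxycyclohex-2-en-1-one
Product: 12 {12-[(5S)-2,5-dihydroxy-6-oxocyclohex-1-en-1-yl]-12-oxododecyl}triphenylphosphonium bromide
Conditions: PPh3 (1.5 equiv), MeCN, reflux, 48 h; precipitate from Et2O
Reagents that add atoms: triphenylphosphine c1ccc(cc1)P(c1ccccc1)c1ccccc1
Why: SN2 quaternisation of a primary alkyl bromide by PPh3 (phosphonium salt formation); the enolised triketone and the secondary alcohol are inert to the neutral phosphine and no base is present, so the stereocentre is safe.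

**Step 5**
Reactants: 12 {12-[(5S)-2,5-dihydroxy-6-oxocyclohex-1-en-1-yl]-12-oxododecyl}triphenylphosphonium bromide; 13 (E)-but-2-enal
Product: 15 (6S)-2-[(12Z,14E)-hexadeca-12,14-dienoyl]-3,6-dihydroxycyclohex-2-en-1-one, via disodium ylide 14 (not isolated)
Conditions: NaN(SiMe3)2 (3.2 equiv), THF–DMPU (10:1), −78 °C to −20 °C; then 13 (1.5 equiv), −78 °C to −20 °C; aq. HCl (1 M) to pH 3, 0 °C
Reagents that add atoms: none
Why: Z-selective Wittig olefination of a non-stabilised ylide under lithium-free conditions: the first equivalent of base turns the acidic triketone into its unreactive sodium enolate and the next two form the ylide carbon and the alkoxide (14, comparable to the carboxylate- and alkoxide-bearing ylides tolerated in ω-carboxyalkyl olefinations), the ylide adds to the aldehyde carbonyl of 13 under kinetic control to give the 12Z alkene while the 14E geometry is bought in 13, and the ring stereocentre is not deprotonated because the adjacent carbonyl is part of the delocalised triketonate.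

**Compound list**
1 | (S)-5-oxotetrahydrofuran-2-carboxylic acid | OC(=O)[C@@H]1CCC(=O)O1 | starting material
2 | (S)-5-oxotetrahydrofuran-2-carbonyl chloride | ClC(=O)[C@@H]1CCC(=O)O1 | intermediate
3 | (S)-5-acetyldihydrofuran-2(3H)-one | CC(=O)[C@@H]1CCC(=O)O1 | intermediate
4 | lithium 1-[(2S)-5-oxooxolan-2-yl]ethen-1-olate | [Li+].C=C([O-])[C@@H]1CCC(=O)O1 | intermediate
5 | lithium (1R,4S)-3-oxo-7-oxabicyclo[2.2.1]heptan-1-olate | [Li+].[O-][C@]12CC[C@H](O1)C(=O)C2 | intermediate
6 | (S)-4-hydroxycyclohexane-1,3-dione | O=C1CC(=O)[C@@H](O)CC1 | intermediate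
7 | 12-bromododecanoic acid | OC(=O)CCCCCCCCCCCBr | starting material
8 | 12-bromododecanoyl chloride | ClC(=O)CCCCCCCCCCCBr | intermediate
9 | (S)-4-hydroxy-3-oxocyclohex-1-en-1-yl 12-bromododecanoate | BrCCCCCCCCCCCC(=O)OC1=CC(=O)[C@@H](O)CC1 | intermediate
10 | (S)-6-hydroxy-3-oxocyclohex-1-en-1-yl 12-bromododecanoate | BrCCCCCCCCCCCC(=O)OC1=CC(=O)CC[C@@H]1O | intermediate
11 | (S)-2-(12-bromododecanoyl)-3,6-dihydroxycyclohex-2-en-1-one | BrCCCCCCCCCCCC(=O)C1=C(O)CC[C@H](O)C1=O | intermediate
12 | {12-[(5S)-2,5-dihydroxy-6-oxocyclohex-1-en-1-yl]-12-oxododecyl}triphenylphosphonium bromide | [Br-].O=C(CCCCCCCCCCC[P+](c1ccccc1)(c1ccccc1)c1ccccc1)C1=C(O)CC[C@H](O)C1=O | intermediate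
13 | (E)-but-2-enal | C/C=C/C=O | starting material
14 | disodium (4S)-3-oxo-2-[12-(triphenyl-λ5-phosphanylidene)dodecanoyl]cyclohex-1-ene-1,4-diolate | [Na+].[Na+].O=C(CCCCCCCCCCC=P(c1ccccc1)(c1ccccc1)c1ccccc1)C1=C([O-])CC[C@H]([O-])C1=O | intermediate
15 | (6S)-2-[(12Z,14E)-hexadeca-12,14-dienoyl]-3,6-dihydroxycyclohex-2-en-1-one | C/C=C/C=C\CCCCCCCCCCC(=O)C1=C(O)CC[C@H](O)C1=O | target

**Step count**
Total steps: 5. Longest linear sequence: 5 (1 → 3 → 6 → 11 → 12 → 15); 7 and 13 enter without steps of their own.

**Three steps most likely to fail**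

Step 2 (the proposed new step). The addition passes through the strained bridged alkoxide 5, and intermolecular Claisen oligomerisation can compete. Any equilibration of enolate 4 towards the methine would erode the enantiomeric purity, which is to be checked by chiral HPLC on 6. The fallback uses only known chemistry, sets out from 3 and comes back at 6. The ketone of 3 is masked with ethylene glycol and PPTS to give (S)-5-(2-methyl-1,3-dioxolan-2-yl)dihydrofuran-2(3H)-one F1. The lactone is opened with MeNHOMe·HCl and AlMe3 to the hydroxy Weinreb amide (S)-4-hydroxy-N-methoxy-N-methyl-4-(2-methyl-1,3-dioxolan-2-yl)butanamide F2, which is silylated (TBSCl, imidazole) to (S)-4-[(tert-butyldimethylsilyl)oxy]-N-methoxy-N-methyl-4-(2-methyl-1,3-dioxolan-2-yl)butanamide F3. The ketone is unmasked (PPTS, wet acetone) to (S)-4-[(tert-butyldimethylsilyl)oxy]-N-methoxy-N-methyl-5-oxohexanamide F4. The kinetic methyl-ketone enolate (LiN(SiMe3)2, THF, −78 to 0 °C) is acylated by the Weinreb amide in an unstrained 6-exo closure to (S)-4-[(tert-butyldimethylsilyl)oxy]cyclohexane-1,3-dione F5, and HF in MeCN gives 6.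

Step 3 (enol esterification and photochemical acyl shift). The triketone product absorbs at the irradiation wavelength (inner filter, secondary photolysis). α-Cleavage next to the carbinol or enone photodimerisation may compete, and cage escape returns 6 and 7. The fallback sets out from 6 (with 8 made from 7 as before) and comes back at 11. The same enol esters 9 and 10 are formed in the flask, and light is replaced by ground-state nucleophilic catalysis: 4-(dimethylamino)pyridine (0.2 equiv) and Et3N in MeCN at rt bring about the known O-to-C acyl transfer of 1,3-dione enol esters. No new compound is made.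

Step 5 (Wittig on the unprotected triketone). The polyanionic ylide 14 may be poorly soluble, and crotonaldehyde can self-condense under base. A Z:E ratio near 9:1 at C12 is expected, so the 12E isomer would have to be removed on AgNO3-impregnated silica. The fallback sets out from 7 (and uses 6) and comes back at 15. It builds the diene before the ring is attached: 7 and PPh3 in refluxing MeCN give (11-carboxyundecyl)triphenylphosphonium bromide F6. Wittig olefination (NaN(SiMe3)2, 2.1 equiv, THF, −78 °C, then 13) gives (12Z,14E)-hexadeca-12,14-dienoic acid F7. Coupling of F7 with 6 (N,N'-dicyclohexylcarbodiimide, 4-(dimethylamino)pyridine, CH2Cl2) forms the enol esters (S)-4-hydroxy-3-oxocyclohex-1-en-1-yl (12Z,14E)-hexadeca-12,14-dienoate F8 and (S)-6-hydroxy-3-oxocyclohex-1-en-1-yl (12Z,14E)-hexadeca-12,14-dienoate F9 in the flask. The pyridine catalyst then isomerises them thermally to 15, because light cannot be used once the diene is present.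

**Further compounds**
F1 | step 2 | (S)-5-(2-methyl-1,3-dioxolan-2-yl)dihydrofuran-2(3H)-one | CC1(OCCO1)[C@@H]1CCC(=O)O1
F2 | step 2 | (S)-4-hydroxy-N-methoxy-N-methyl-4-(2-methyl-1,3-dioxolan-2-yl)butanamide | CON(C)C(=O)CC[C@H](O)C1(C)OCCO1
F3 | step 2 | (S)-4-[(tert-butyldimethylsilyl)oxy]-N-methoxy-N-methyl-4-(2-methyl-1,3-dioxolan-2-yl)butanamide | CON(C)C(=O)CC[C@H](O[Si](C)(C)C(C)(C)C)C1(C)OCCO1
F4 | step 2 | (S)-4-[(tert-butyldimethylsilyl)oxy]-N-methoxy-N-methyl-5-oxohexanamide | CON(C)C(=O)CC[C@H](O[Si](C)(C)C(C)(C)C)C(C)=O
F5 | step 2 | (S)-4-[(tert-butyldimethylsilyl)oxy]cyclohexane-1,3-dione | O=C1CC(=O)[C@@H](O[Si](C)(C)C(C)(C)C)CC1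
F0 | step 3 | none | none
F6 | step 5 | (11-carboxyundecyl)triphenylphosphonium bromide | [Br-].OC(=O)CCCCCCCCCCC[P+](c1ccccc1)(c1ccccc1)c1ccccc1
F7 | step 5 | (12Z,14E)-hexadeca-12,14-dienoic acid | C/C=C/C=C\CCCCCCCCCCC(=O)O
F8 | step 5 | (S)-4-hydroxy-3-oxocyclohex-1-en-1-yl (12Z,14E)-hexadeca-12,14-dienoate | C/C=C/C=C\CCCCCCCCCCC(=O)OC1=CC(=O)[C@@H](O)CC1
F9 | step 5 | (S)-6-hydroxy-3-oxocyclohex-1-en-1-yl (12Z,14E)-hexadeca-12,14-dienoate | C/C=C/C=C\CCCCCCCCCCC(=O)OC1=CC(=O)CC[C@@H]1O
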